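**Retrosynthetic overview**
1. Target ⇒ the (E)-C1'=C2' bond and the dihydropyranone ring (last ring formed) are made in one pot by ring-closing/cross-metathesis of triene acrylate 18 with terminal alkene 13.
2. 13 ⇒ acetylation and deboronation of 10; C4' comes from a phosphoric-acid-catalysed allylboration of aldehyde 8.
3. 8 ⇒ a new iminium/boronate oxa-Michael cyclisation of δ-hydroxy enal 6 sets the C6'–O bond and stereocentre; it forms a temporary 1,3,2-dioxaborinane (first ring formed), which is also the only protecting group.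
4. 6 ⇒ cross-metathesis of 4 with crotonaldehyde; 4 ⇒ 3-phenylpropanal + allylBpin by phosphoric-acid-catalysed allylboration (first stereocentre, C8').
5. 18 ⇒ acrolein + allylBpin (same organocatalytic allylboration, lactone C6), then acryloyl chloride.

Assumption: the SMILES is taken literally, i.e. 6S at the lactone carbon and R at each side-chain carbinol carbon (C4', C6', C8', counted from the lactone); (R)-TRIP is taken to deliver allyl to the Re face of RCHO, as it does for benzaldehyde.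

**Route**

Step 1
Reactants: 1 3-phenylpropanal; 2 2-allyl-4,4,5,5-tetramethyl-1,3,2-dioxaborolane (allylBpin)
Product: 4 (3R)-1-phenylhex-5-en-3-ol, via borate ester 3 (not isolated)
Conditions: (S)-TRIP phosphoric acid (5 mol %), toluene, −30 °C; aq. work-up
Reagents that add atoms: none
Why: Chiral phosphoric-acid-catalysed allylboration through a chair transition state in which the acid bridges the boronate oxygen and the formyl H; the (S) acid sends allyl to the Si face and sets C8' as R (about 90% ee expected for this aldehyde class, and the minor enantiomer becomes a separable diastereomer in step 4).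

Step 2
Reactants: 4 (3R)-1-phenylhex-5-en-3-ol; 5 (2E)-but-2-enal
Product: 6 (2E,5R)-5-hydroxy-7-phenylhept-2-enal
Conditions: Hoveyda–Grubbs II (3 mol %), 5 (5 equiv), CH2Cl2, 40 °C
Reagents that add atoms: none
Why: Olefin cross-metathesis of a type I homoallylic alcohol with an enal is reliably E-selective, tolerates the free hydroxyl and does not touch the stereocentre.

Step 3
Reactants: 6 (2E,5R)-5-hydroxy-7-phenylhept-2-enal
Product: 8 2-[(4R,6R)-2-phenyl-6-(2-phenylethyl)-1,3,2-dioxaborinan-4-yl]acetaldehyde, via boronic hemiester 7 (not isolated)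
Conditions: PhB(OH)2 (1.2 equiv), (S)-α,α-diphenylprolinol TMS ether (20 mol %), PhCO2H (20 mol %), toluene, 0 °C → rt; short silica plug
Reagents that add atoms: phenylboronic acid, OB(O)c1ccccc1
Why: Proposed new method: an iminium-activated, boron-tethered intramolecular oxa-Michael addition in which the amine converts the enal into an iminium ion, the C5 hydroxyl reversibly forms hemiester 7, the benzoate counter-ion binds boron to give a nucleophilic hydroxyboronate, and its B–O oxygen (the boronic acid acts as hydroxide surrogate and supplies O6') adds 6-exo-trig to Cβ through a chair with the phenethyl group equatorial, after which the enamine is hydrolysed by the water released on ester formation; the (S) catalyst blocks the face that would give the trans ring, so catalyst, the chair preference and thermodynamics (the addition is reversible) all favour the cis-4,6-diequatorial boronate with C6' = R; the closest known reactions are the amine–thiourea-catalysed boronic acid oxy-Michael addition to hydroxy enones and the diarylprolinol-catalysed oxime oxa-Michael addition to enals.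

Step 4
Reactants: 8 2-[(4R,6R)-2-phenyl-6-(2-phenylethyl)-1,3,2-dioxaborinan-4-yl]acetaldehyde; 2 allylBpin
Product: 10 (2R)-1-[(4S,6R)-2-phenyl-6-(2-phenylethyl)-1,3,2-dioxaborinan-4-yl]pent-4-en-2-ol, via borate ester 9 (not isolated)
Conditions: (R)-TRIP phosphoric acid (5–10 mol %), toluene, −30 °C; aq. work-up, re-concentrate from toluene
Reagents that add atoms: none
Why: The same phosphoric-acid-catalysed allylboration under catalyst control, with the (R) acid attacking the Re face to set C4' as R (anti to C6'); the diequatorial cis-boronate stays on O6'/O8' so only the new hydroxyl is free (ring C4 is labelled S here only because the CIP priorities change, not the geometry).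

Step 5
Reactants: 10 (2R)-1-[(4S,6R)-2-phenyl-6-(2-phenylethyl)-1,3,2-dioxaborinan-4-yl]pent-4-en-2-ol
Product: 11 (2R)-1-[(4R,6R)-2-phenyl-6-(2-phenylethyl)-1,3,2-dioxaborinan-4-yl]pent-4-en-2-yl acetate
Conditions: Ac2O (1.5 equiv), pyridine, DMAP (5 mol %), CH2Cl2, 0 °C → rt
Reagents that add atoms: acetic anhydride, CC(=O)OC(C)=O
Why: DMAP-catalysed O-acylation of the only free hydroxyl proceeds with retention at C4' while the boronate masks the 6',8'-diol.

Step 6
Reactants: 11 (2R)-1-[(4R,6R)-2-phenyl-6-(2-phenylethyl)-1,3,2-dioxaborinan-4-yl]pent-4-en-2-yl acetate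
Product: 13 (4R,6R,8R)-6,8-dihydroxy-10-phenyldec-1-en-4-yl acetate, via phenoxyborate 12 (not isolated)
Conditions: 30% aq. H2O2, pH 7 phosphate buffer, THF, 0 °C
Reagents that add atoms: none
Why: Oxidative deboronation (1,2-aryl shift from boron to peroxide oxygen, then hydrolysis of the borate) frees the syn-diol at neutral pH, where acetate hydrolysis and 1,3-acyl migration do not compete and the terminal alkene is inert.

Step 7
Reactants: 14 prop-2-enal (acrolein); 2 allylBpin
Product: 16 (3S)-hexa-1,5-dien-3-ol, via borate ester 15 (not isolated)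
Conditions: (S)-TRIP phosphoric acid (5 mol %), toluene, −30 °C; aq. work-up; volatile product kept as a dried solution or concentrated cold
Reagents that add atoms: none
Why: Phosphoric-acid-catalysed allylboration of an enal, a favourable substrate class; the (S) acid directs allyl to the Si face, which gives the (3S) dienol, the future lactone C6.

Step 8
Reactants: 16 (3S)-hexa-1,5-dien-3-ol; 17 prop-2-enoyl chloride
Product: 18 (3S)-hexa-1,5-dien-3-yl prop-2-enoate
Conditions: Et3N (2 equiv), DMAP (5 mol %), CH2Cl2, 0 °C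
Reagents that add atoms: none
Why: Nucleophilic acyl substitution on the acid chloride acylates the secondary allylic alcohol without involving the stereocentre.

Step 9
Reactants: 18 (3S)-hexa-1,5-dien-3-yl prop-2-enoate; 13 (4R,6R,8R)-6,8-dihydroxy-10-phenyldec-1-en-4-yl acetate
Product: 20 (6S)-6-[(1E,4R,6R,8R)-4-acetoxy-6,8-dihydroxy-10-phenyldec-1-en-1-yl]-5,6-dihydro-2H-pyran-2-one, via vinyl lactone 19 (not isolated)
Conditions: Hoveyda–Grubbs II (3 mol %), 18 (2.5 equiv), CH2Cl2 (0.05 M), 40 °C, 2 h; then 13 (1 equiv), Hoveyda–Grubbs II (5 mol %), 40 °C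
Reagents that add atoms: none
Why: One-pot ring-closing/cross-metathesis in which the Ru carbene loads on the allyl end of 18 and closes the six-membered enoate ring to 19 (faster than five-ring closure onto the hindered allylic vinyl group), and the type II vinyl group of 19 then couples with the type I alkene of 13 with thermodynamic E selectivity, leaving hydroxyls, acetate and all four stereocentres untouched.

**Compound list**
1 | 3-phenylpropanal | O=CCCc1ccccc1 | starting material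
2 | 2-allyl-4,4,5,5-tetramethyl-1,3,2-dioxaborolane (allylBpin) | C=CCB1OC(C)(C)C(C)(C)O1 | starting material
3 | 4,4,5,5-tetramethyl-2-{[(3R)-1-phenylhex-5-en-3-yl]oxy}-1,3,2-dioxaborolane | C=CC[C@H](OB1OC(C)(C)C(C)(C)O1)CCc2ccccc2 | intermediate
4 | (3R)-1-phenylhex-5-en-3-ol | C=CC[C@H](O)CCc1ccccc1 | intermediate
5 | (2E)-but-2-enal | C/C=C/C=O | starting material
6 | (2E,5R)-5-hydroxy-7-phenylhept-2-enal | O=C/C=C/C[C@H](O)CCc1ccccc1 | intermediate
7 | (2E,5R)-5-{[hydroxy(phenyl)boranyl]oxy}-7-phenylhept-2-enal | O=C/C=C/C[C@H](OB(O)c1ccccc1)CCc2ccccc2 | intermediate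
8 | 2-[(4R,6R)-2-phenyl-6-(2-phenylethyl)-1,3,2-dioxaborinan-4-yl]acetaldehyde | O=CC[C@H]1C[C@@H](CCc2ccccc2)OB(c2ccccc2)O1 | intermediate
9 | 4,4,5,5-tetramethyl-2-({(2R)-1-[(4R,6R)-2-phenyl-6-(2-phenylethyl)-1,3,2-dioxaborinan-4-yl]pent-4-en-2-yl}oxy)-1,3,2-dioxaborolane | C=CC[C@@H](OB2OC(C)(C)C(C)(C)O2)C[C@H]1C[C@@H](CCc3ccccc3)OB(c3ccccc3)O1 | intermediate
10 | (2R)-1-[(4S,6R)-2-phenyl-6-(2-phenylethyl)-1,3,2-dioxaborinan-4-yl]pent-4-en-2-ol | C=CC[C@@H](O)C[C@H]1C[C@@H](CCc2ccccc2)OB(c2ccccc2)O1 | intermediate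
11 | (2R)-1-[(4R,6R)-2-phenyl-6-(2-phenylethyl)-1,3,2-dioxaborinan-4-yl]pent-4-en-2-yl acetate | C=CC[C@@H](OC(C)=O)C[C@H]1C[C@@H](CCc2ccccc2)OB(c2ccccc2)O1 | intermediate
12 | (2R)-1-[(4R,6R)-2-phenoxy-6-(2-phenylethyl)-1,3,2-dioxaborinan-4-yl]pent-4-en-2-yl acetate | C=CC[C@@H](OC(C)=O)C[C@H]1C[C@@H](CCc2ccccc2)OB(Oc2ccccc2)O1 | intermediate
13 | (4R,6R,8R)-6,8-dihydroxy-10-phenyldec-1-en-4-yl acetate | C=CC[C@@H](OC(C)=O)C[C@H](O)C[C@H](O)CCc1ccccc1 | intermediate
14 | prop-2-enal (acrolein) | C=CC=O | starting material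
15 | 2-{[(3S)-hexa-1,5-dien-3-yl]oxy}-4,4,5,5-tetramethyl-1,3,2-dioxaborolane | C=CC[C@H](OB1OC(C)(C)C(C)(C)O1)C=C | intermediate
16 | (3S)-hexa-1,5-dien-3-ol | C=CC[C@H](O)C=C | intermediate
17 | prop-2-enoyl chloride | C=CC(=O)Cl | starting material
18 | (3S)-hexa-1,5-dien-3-yl prop-2-enoate | C=CC[C@H](OC(=O)C=C)C=C | intermediate
19 | (6S)-6-ethenyl-5,6-dihydro-2H-pyran-2-one | C=C[C@@H]1CC=CC(=O)O1 | intermediate
20 | (6S)-6-[(1E,4R,6R,8R)-4-acetoxy-6,8-dihydroxy-10-phenyldec-1-en-1-yl]-5,6-dihydro-2H-pyran-2-one (CNP0251907.1) | CC(=O)O[C@H](C/C=C/[C@@H]1CC=CC(=O)O1)C[C@H](O)C[C@H](O)CCc1ccccc1 | target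

**Step count**
Total: 9 steps. Longest linear sequence: 7 (steps 1–6, then 9); steps 7–8 make the second fragment.

**Steps most likely to fail**

Step 3 (the proposed oxa-Michael; the risks are poor turnover, retro-addition, or enamine self-condensation of 8). The fallback uses known chemistry, sets out from 6 and rejoins the route at 13. Compound 6 is treated with acetaldehyde and Bi(NO3)3·5H2O (10 mol %) in CH2Cl2 at rt, the known bismuth-mediated hemiacetal/oxa-conjugate addition of δ-hydroxy enals. Under substrate control this gives the all-equatorial acetal 2-[(2R,4R,6R)-2-methyl-6-(2-phenylethyl)-1,3-dioxan-4-yl]acetaldehyde F1. Allylboration as in step 4 passes through the borate ester 4,4,5,5-tetramethyl-2-({(2R)-1-[(2R,4S,6R)-2-methyl-6-(2-phenylethyl)-1,3-dioxan-4-yl]pent-4-en-2-yl}oxy)-1,3,2-dioxaborolane F2 to the alcohol (2R)-1-[(2R,4S,6R)-2-methyl-6-(2-phenylethyl)-1,3-dioxan-4-yl]pent-4-en-2-ol F3. Acetylation as in step 5 gives (2R)-1-[(2R,4R,6R)-2-methyl-6-(2-phenylethyl)-1,3-dioxan-4-yl]pent-4-en-2-yl acetate F4. Hydrolysis of the ethylidene acetal (80% aq. AcOH, 60 °C) then delivers 13; the acetal cannot migrate, so this series also removes any concern about boronate migration.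

Step 4 (the Lewis-acidic boronate and the two β/δ-oxygens may erode catalyst control and give a poor C4' ratio). The fallback sets out from 8 and rejoins at 11; it replaces asymmetric induction by a stereoconvergent sequence. Compound 8 is allylated with 2 without catalyst (toluene, rt), which gives, through 9 and its epimeric borate ester 4,4,5,5-tetramethyl-2-({(2S)-1-[(4R,6R)-2-phenyl-6-(2-phenylethyl)-1,3,2-dioxaborinan-4-yl]pent-4-en-2-yl}oxy)-1,3,2-dioxaborolane F5, a mixture of 10 and its C2 epimer (2S)-1-[(4S,6R)-2-phenyl-6-(2-phenylethyl)-1,3,2-dioxaborinan-4-yl]pent-4-en-2-ol F6. The two diastereomers are separated by chromatography. Compound 10 goes through step 5 with retention, and F6 is esterified under Mitsunobu conditions (PPh3, DIAD, AcOH, THF, 0 °C) with inversion, so both converge on 11.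

Step 9 (cross-metathesis of the type II vinyl lactone can be slow, 13 can homodimerise, and the 6-epimer arising from the minor enantiomer of 18 would be hard to remove). The fallback sets out from 11 and rejoins at 20; it builds the lactone on the chain instead of coupling it. Cross-metathesis of 11 with 5 (Hoveyda–Grubbs II, CH2Cl2, 40 °C) gives (2R,4E)-6-oxo-1-[(4R,6R)-2-phenyl-6-(2-phenylethyl)-1,3,2-dioxaborinan-4-yl]hex-4-en-2-yl acetate F7. (S)-TRIP-catalysed allylboration with 2 passes through the borate ester (2R,4E,6S)-1-[(4R,6R)-2-phenyl-6-(2-phenylethyl)-1,3,2-dioxaborinan-4-yl]-6-[(4,4,5,5-tetramethyl-1,3,2-dioxaborolan-2-yl)oxy]nona-4,8-dien-2-yl acetate F8 to the dienol (2R,4E,6S)-6-hydroxy-1-[(4R,6R)-2-phenyl-6-(2-phenylethyl)-1,3,2-dioxaborinan-4-yl]nona-4,8-dien-2-yl acetate F9; here the new diastereomer is separable because the centre is made on the chain. Acylation with 17 (Et3N, DMAP) gives (2R,4E,6S)-1-[(4R,6R)-2-phenyl-6-(2-phenylethyl)-1,3,2-dioxaborinan-4-yl]-6-(prop-2-enoyloxy)nona-4,8-dien-2-yl acetate F10. Ring-closing metathesis (Grubbs II, CH2Cl2, 40 °C) gives (2R,4E)-5-[(2S)-6-oxo-3,6-dihydro-2H-pyran-2-yl]-1-[(4R,6R)-2-phenyl-6-(2-phenylethyl)-1,3,2-dioxaborinan-4-yl]pent-4-en-2-yl acetate F11. Buffered H2O2 as in step 6 then removes the boronate through (2R,4E)-5-[(2S)-6-oxo-3,6-dihydro-2H-pyran-2-yl]-1-[(4R,6R)-2-phenoxy-6-(2-phenylethyl)-1,3,2-dioxaborinan-4-yl]pent-4-en-2-yl acetate F12 and gives 20.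

**Further compounds**
F1 | step 3 | 2-[(2R,4R,6R)-2-methyl-6-(2-phenylethyl)-1,3-dioxan-4-yl]acetaldehyde | O=CC[C@H]1C[C@@H](CCc2ccccc2)O[C@@H](C)O1
F2 | step 3 | 4,4,5,5-tetramethyl-2-({(2R)-1-[(2R,4S,6R)-2-methyl-6-(2-phenylethyl)-1,3-dioxan-4-yl]pent-4-en-2-yl}oxy)-1,3,2-dioxaborolane | C=CC[C@@H](OB2OC(C)(C)C(C)(C)O2)C[C@H]1C[C@@H](CCc3ccccc3)O[C@@H](C)O1
F3 | step 3 | (2R)-1-[(2R,4S,6R)-2-methyl-6-(2-phenylethyl)-1,3-dioxan-4-yl]pent-4-en-2-ol | C=CC[C@@H](O)C[C@H]1C[C@@H](CCc2ccccc2)O[C@@H](C)O1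
F4 | step 3 | (2R)-1-[(2R,4R,6R)-2-methyl-6-(2-phenylethyl)-1,3-dioxan-4-yl]pent-4-en-2-yl acetate | C=CC[C@@H](OC(C)=O)C[C@H]1C[C@@H](CCc2ccccc2)O[C@@H](C)O1
F5 | step 4 | 4,4,5,5-tetramethyl-2-({(2S)-1-[(4R,6R)-2-phenyl-6-(2-phenylethyl)-1,3,2-dioxaborinan-4-yl]pent-4-en-2-yl}oxy)-1,3,2-dioxaborolane | C=CC[C@H](OB2OC(C)(C)C(C)(C)O2)C[C@H]1C[C@@H](CCc3ccccc3)OB(c3ccccc3)O1
F6 | step 4 | (2S)-1-[(4S,6R)-2-phenyl-6-(2-phenylethyl)-1,3,2-dioxaborinan-4-yl]pent-4-en-2-ol | C=CC[C@H](O)C[C@H]1C[C@@H](CCc2ccccc2)OB(c2ccccc2)O1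
F7 | step 9 | (2R,4E)-6-oxo-1-[(4R,6R)-2-phenyl-6-(2-phenylethyl)-1,3,2-dioxaborinan-4-yl]hex-4-en-2-yl acetate | O=C/C=C/C[C@@H](OC(C)=O)C[C@H]1C[C@@H](CCc2ccccc2)OB(c2ccccc2)O1
F8 | step 9 | (2R,4E,6S)-1-[(4R,6R)-2-phenyl-6-(2-phenylethyl)-1,3,2-dioxaborinan-4-yl]-6-[(4,4,5,5-tetramethyl-1,3,2-dioxaborolan-2-yl)oxy]nona-4,8-dien-2-yl acetate | C=CC[C@H](OB2OC(C)(C)C(C)(C)O2)/C=C/C[C@@H](OC(C)=O)C[C@H]1C[C@@H](CCc3ccccc3)OB(c3ccccc3)O1
F9 | step 9 | (2R,4E,6S)-6-hydroxy-1-[(4R,6R)-2-phenyl-6-(2-phenylethyl)-1,3,2-dioxaborinan-4-yl]nona-4,8-dien-2-yl acetate | C=CC[C@H](O)/C=C/C[C@@H](OC(C)=O)C[C@H]1C[C@@H](CCc2ccccc2)OB(c2ccccc2)O1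
F10 | step 9 | (2R,4E,6S)-1-[(4R,6R)-2-phenyl-6-(2-phenylethyl)-1,3,2-dioxaborinan-4-yl]-6-(prop-2-enoyloxy)nona-4,8-dien-2-yl acetate | C=CC[C@H](OC(=O)C=C)/C=C/C[C@@H](OC(C)=O)C[C@H]1C[C@@H](CCc2ccccc2)OB(c2ccccc2)O1
F11 | step 9 | (2R,4E)-5-[(2S)-6-oxo-3,6-dihydro-2H-pyran-2-yl]-1-[(4R,6R)-2-phenyl-6-(2-phenylethyl)-1,3,2-dioxaborinan-4-yl]pent-4-en-2-yl acetate | CC(=O)O[C@H](C/C=C/[C@@H]1CC=CC(=O)O1)C[C@H]2C[C@@H](CCc3ccccc3)OB(c3ccccc3)O2
F12 | step 9 | (2R,4E)-5-[(2S)-6-oxo-3,6-dihydro-2H-pyran-2-yl]-1-[(4R,6R)-2-phenoxy-6-(2-phenylethyl)-1,3,2-dioxaborinan-4-yl]pent-4-en-2-yl acetate | CC(=O)O[C@H](C/C=C/[C@@H]1CC=CC(=O)O1)C[C@H]2C[C@@H](CCc3ccccc3)OB(Oc3ccccc3)O2
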